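## Retrosynthetic overview

- The target is opened at the C1–Ca bond: an aryl allyl carbonate (from resorcinol) and a bicyclic silyl dienol ether (the decalin) are joined late by an iridium-catalysed allylic alkylation that sets C1 and Ca.
- After the union: cross-metathesis and hydrogenation make the isobutyl group, MeLi builds both tertiary carbinols (C4 and C11), then double ortho-formylation and O-demethylation finish the arene.
- Decalin: ring A is bought as cyclohexane-1,3-dione; ring B is closed onto it by conjugate methylation (C10), enolate alkylation and ring-closing metathesis, then hydrogenation/equilibration (C5, C7).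
- Aryl part: resorcinol → 1,3,5-trimethoxybenzene (Ir C–H borylation/oxidation) → aldehyde → cinnamyl carbonate.

Assumption: eudesmane numbering is used for the decalin (C1 side-chain carbon, C4 carbinol, C5 ring-fusion H, C7 C3 unit, C10 angular methyl), Ca is the benzylic carbon, α/β mean below/above the plane in the usual eudesmane drawing (ring A left, C10 above C5); read this way the target SMILES is 1β-side chain, 4α-OH, 5β-H, 7α-(2-hydroxypropan-2-yl), 10α-CH3 and S at Ca; each chiral ligand is used as the enantiomer that gives the stated configuration.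

## Route

**Aryl fragment**

Step 1
Reactants: 1 resorcinol
Product: 2 1,3-dimethoxybenzene
Conditions: MeI, K2CO3, acetone, reflux
Reagents that add atoms: iodomethane, CI
Why: Williamson O-methylation of both phenols; no stereocentre.

Step 2
Reactants: 2 1,3-dimethoxybenzene
Product: 4 3,5-dimethoxyphenol, via 3,5-dimethoxyphenylboronic acid pinacol ester 3 (not isolated)
Conditions: [Ir(cod)(OMe)]2 (1 mol%), dtbpy, B2pin2 (0.6 equiv), THF, 80 °C; then KHSO5 (Oxone), acetone/H2O, rt
Reagents that add atoms: bis(pinacolato)diboron, CC1(C)OB(OC1(C)C)B1OC(C)(C)C(C)(C)O1 (boron in 3 only); potassium peroxymonosulfate, [K+].[O-]S(=O)(=O)OO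
Why: Sterically controlled iridium-catalysed aromatic C–H borylation occurs at C5, the only position not ortho to a methoxy group, and oxidation of the C–B bond gives the phenol (C–H borylation/oxidation).

Step 3
Reactants: 4 3,5-dimethoxyphenol
Product: 5 1,3,5-trimethoxybenzene
Conditions: MeI, K2CO3, acetone, reflux
Reagents that add atoms: iodomethane, CI
Why: Williamson ether synthesis.

Step 4
Reactants: 5 1,3,5-trimethoxybenzene
Product: 7 2,4,6-trimethoxybenzaldehyde, via aryl N,N-dimethyliminium chloride 6 (not isolated)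
Conditions: POCl3, DMF, 0 °C → rt; then H2O
Reagents that add atoms: N,N-dimethylformamide, CN(C)C=O; water, O
Why: Vilsmeier–Haack formylation of the strongly activated arene, the iminium being hydrolysed on work-up.

Step 5
Reactants: 7 2,4,6-trimethoxybenzaldehyde; 8 3-methoxy-3-oxopropanoic acid (monomethyl malonate)
Product: 10 methyl (E)-3-(2,4,6-trimethoxyphenyl)prop-2-enoate, via arylidene malonic half ester 9 (not isolated)
Conditions: pyridine, piperidine (cat.), 100 °C
Reagents that add atoms: none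
Why: Knoevenagel–Doebner condensation with decarboxylation gives the E-cinnamate.

Step 6
Reactants: 10 methyl (E)-3-(2,4,6-trimethoxyphenyl)prop-2-enoate
Product: 11 (E)-3-(2,4,6-trimethoxyphenyl)prop-2-en-1-ol
Conditions: i-Bu2AlH (2.2 equiv), CH2Cl2, −78 °C
Reagents that add atoms: none
Why: 1,2-reduction of the conjugated ester by the aluminium hydride leaves the alkene intact.

Step 7
Reactants: 11 (E)-3-(2,4,6-trimethoxyphenyl)prop-2-en-1-ol
Product: 12 methyl (E)-3-(2,4,6-trimethoxyphenyl)prop-2-en-1-yl carbonate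
Conditions: ClCO2Me, pyridine, CH2Cl2, 0 °C; used at once
Reagents that add atoms: methyl chloroformate, COC(=O)Cl
Why: O-acylation gives the allylic carbonate leaving group needed for allyl-metal formation.

**Decalin fragment**

Step 8
Reactants: 13 cyclohexane-1,3-dione
Product: 14 3-ethoxycyclohex-2-en-1-one
Conditions: EtOH, p-TsOH (cat.), toluene, reflux (Dean–Stark)
Reagents that add atoms: ethanol, CCO
Why: Acid-catalysed enol etherification gives the vinylogous ester.

Step 9
Reactants: 14 3-ethoxycyclohex-2-en-1-one; 15 allylmagnesium bromide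
Product: 17 3-allylcyclohex-2-en-1-one, via bromomagnesium tertiary alkoxide 16 (not isolated)
Conditions: THF, 0 °C; then 1 M HCl, 0 °C (brief)
Reagents that add atoms: water, O
Why: Stork–Danheiser sequence, 1,2-addition to the vinylogous ester followed by acid hydrolysis with carbonyl transposition.

Step 10
Reactants: 17 3-allylcyclohex-2-en-1-one; 18 methyl 2-(bromomethyl)prop-2-enoate
Product: 20 methyl 2-{[(2S)-2-allyl-2-methyl-6-oxocyclohexyl]methyl}prop-2-enoate (C5 epimer mixture), via dimethylaluminium enolate 19 (not isolated)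
Conditions: Me3Al (1.4 equiv), CuTC (copper thiophene-2-carboxylate, 2 mol%), BINOL phosphoramidite P1 (4 mol%), Et2O, −30 °C; then MeLi (1.4 equiv), THF, −78 °C; 18, −78 → 0 °C
Reagents that add atoms: trimethylaluminium, C[Al](C)C
Why: Copper-catalysed asymmetric conjugate addition sets the quaternary C10 (S, ligand control), and the regiodefined enolate, activated as its aluminate, is alkylated at C5 by the allylic bromide; the C5 configuration is not controlled here and is corrected in step 12.

Step 11
Reactants: 20 methyl 2-{[(2S)-2-allyl-2-methyl-6-oxocyclohexyl]methyl}prop-2-enoate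
Product: 21 methyl 10α-methyl-4-oxodecal-7-ene-7-carboxylate (C5 epimer mixture)
Conditions: second-generation Grubbs catalyst RuCl2(=CHPh)(PCy3)(H2IMes) (3 mol%), CH2Cl2, 40 °C
Reagents that add atoms: none
Why: Ring-closing metathesis of the allyl group with the acrylate alkene closes ring B as a cyclohexene carboxylate.

Step 12
Reactants: 21 methyl 10α-methyl-4-oxodecal-7-ene-7-carboxylate
Product: 23 methyl 10α-methyl-4-oxo-5βH-decalin-7α-carboxylate, via hydrogenated keto ester epimer mixture 22 (not isolated)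
Conditions: H2 (1 atm), Pd/C, MeOH, rt; filter; NaOMe (0.3 equiv), MeOH, 40 °C
Reagents that add atoms: none
Why: Catalytic hydrogenation of the enoate followed by base equilibration of both enolisable centres should give the thermodynamically preferred trans-fused ketone (5β-H) with the equatorial ester (7α, cis to the angular methyl), which fixes C5 and C7 relative to C10.

Step 13
Reactants: 23 methyl 10α-methyl-4-oxo-5βH-decalin-7α-carboxylate
Product: 25 methyl 10α-methyl-4-oxo-5βH-decal-2-ene-7α-carboxylate, via trimethylsilyl enol ether 24 (not isolated)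
Conditions: LiN(i-Pr)2 (1.05 equiv), Me3SiCl, THF, −78 °C; then Pd(OAc)2 (1 equiv), MeCN, rt
Reagents that add atoms: chlorotrimethylsilane, C[Si](C)(C)Cl (silicon in 24 only)
Why: Saegusa–Ito oxidation, kinetic enolisation taking the less hindered C3 side, so the enone forms at C2=C3.

Step 14
Reactants: 25 methyl 10α-methyl-4-oxo-5βH-decal-2-ene-7α-carboxylate
Product: 26 methyl 10α-methyl-4-(trimethylsilyloxy)-5βH-decala-1,3-diene-7α-carboxylate
Conditions: Me3SiOTf, Et3N, CH2Cl2, 0 °C → rt
Reagents that add atoms: trimethylsilyl triflate, C[Si](C)(C)OS(=O)(=O)C(F)(F)F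
Why: Soft enolisation under equilibrating conditions is expected to remove a C1 (γ) proton, because the alternative C5 proton is a hindered ring-fusion methine whose enol ether would be tetrasubstituted and strained against C6, giving the linear silyl dienol ether.

**Union and endgame**

Step 15
Reactants: 26 methyl 10α-methyl-4-(trimethylsilyloxy)-5βH-decala-1,3-diene-7α-carboxylate; 12 methyl (E)-3-(2,4,6-trimethoxyphenyl)prop-2-en-1-yl carbonate
Product: 27 methyl 1β-[(1S)-1-(2,4,6-trimethoxyphenyl)prop-2-enyl]-10α-methyl-4-oxo-5βH-decal-2-ene-7α-carboxylate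
Conditions: [Ir(cod)Cl]2 (2 mol%), BINOL phosphoramidite P2 with N,N-bis[1-(2-methoxyphenyl)ethyl] arm (4 mol%, pre-activated with n-PrNH2), KF, 18-crown-6, THF, 35 °C
Reagents that add atoms: none
Why: Proposed new method: the cyclometalated iridium phosphoramidite ionises the carbonate to a cationic π-allyl complex, which the fluoride-activated ketone silyl dienol ether attacks through its terminal carbon C1 (vinylogous attack that restores the enone) at the aryl-bearing allyl terminus (branched selectivity, reinforced by the trimethoxyphenyl donor); C1 is set by approach anti to the axial 10α-methyl (1β substituent) and Ca (S) by the ligand-controlled face of the allyl unit, the closest known reaction type being iridium-catalysed asymmetric allylic alkylation of trimethylsilyl enolates of vinylogous esters and of dioxinone silyl dienolates, not yet shown for a ketone dienol ether with a neopentyl terminus or a 2,6-dialkoxy cinnamyl partner.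

Step 16
Reactants: 27 methyl 1β-[(1S)-1-(2,4,6-trimethoxyphenyl)prop-2-enyl]-10α-methyl-4-oxo-5βH-decal-2-ene-7α-carboxylate; 28 2-methylbut-2-ene
Product: 29 methyl 1β-[(1S)-3-methyl-1-(2,4,6-trimethoxyphenyl)but-2-enyl]-10α-methyl-4-oxo-5βH-decal-2-ene-7α-carboxylate
Conditions: second-generation Hoveyda–Grubbs catalyst RuCl2(=CH-C6H4-2-O-i-Pr)(H2IMes) (5 mol%), 1,4-benzoquinone (10 mol%), 28 (excess), CH2Cl2, 40 °C
Reagents that add atoms: none
Why: Olefin cross-metathesis of the terminal vinyl group with 2-methylbut-2-ene installs the isopropylidene end, benzoquinone suppressing alkene migration towards Ca.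

Step 17
Reactants: 29 methyl 1β-[(1S)-3-methyl-1-(2,4,6-trimethoxyphenyl)but-2-enyl]-10α-methyl-4-oxo-5βH-decal-2-ene-7α-carboxylate
Product: 30 methyl 1β-[(1S)-3-methyl-1-(2,4,6-trimethoxyphenyl)butyl]-10α-methyl-4-oxo-5βH-decalin-7α-carboxylate
Conditions: H2 (3 atm), [Ir(cod)(PCy3)(py)]PF6 (5 mol%), CH2Cl2, rt
Reagents that add atoms: none
Why: Homogeneous hydrogenation with Crabtree's catalyst reduces the enone and side-chain alkenes without the allylic isomerisation that could erode Ca or C1; no new stereocentre is formed.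

Step 18
Reactants: 30 methyl 1β-[(1S)-3-methyl-1-(2,4,6-trimethoxyphenyl)butyl]-10α-methyl-4-oxo-5βH-decalin-7α-carboxylate
Product: 31 1β-[(1S)-3-methyl-1-(2,4,6-trimethoxyphenyl)butyl]-7α-(2-hydroxypropan-2-yl)-4β,10α-dimethyl-5βH-decalin-4α-ol
Conditions: MeLi (6 equiv), THF, −78 → 0 °C; H2O
Reagents that add atoms: methyllithium, [Li]C
Why: 1,2-addition of methyllithium, the C4 ketone being attacked along the equatorial trajectory because the axial face is blocked by the syn-axial 10α-methyl (giving the axial 4α-OH, cis to the angular methyl), while double addition to the ester gives the C11 carbinol.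

Step 19
Reactants: 31 1β-[(1S)-3-methyl-1-(2,4,6-trimethoxyphenyl)butyl]-7α-(2-hydroxypropan-2-yl)-4β,10α-dimethyl-5βH-decalin-4α-ol
Product: 34 5-[(1S)-1-(4α-hydroxy-7α-(2-hydroxypropan-2-yl)-4β,10α-dimethyl-5βH-decalin-1β-yl)-3-methylbutyl]-2,4,6-trimethoxybenzene-1,3-dicarbaldehyde, via monoformyl lithium hemiaminal 32 (not isolated), via bisformyl lithium hemiaminal 33 (not isolated)
Conditions: n-BuLi (3.3 equiv), TMEDA, THF, 0 °C; DMF (1.2 equiv), −78 → 0 °C; n-BuLi (1.5 equiv), 0 °C; DMF (3 equiv); 1 M HCl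
Reagents that add atoms: N,N-dimethylformamide, CN(C)C=O
Why: Directed ortho-metalation at each aryl C–H flanked by two methoxy groups followed by formylation with DMF, the first formyl group staying masked as its lithium α-amino alkoxide during the second lithiation and the carbinols as alkoxides.

Step 20
Reactants: 34 5-[(1S)-1-(4α-hydroxy-7α-(2-hydroxypropan-2-yl)-4β,10α-dimethyl-5βH-decalin-1β-yl)-3-methylbutyl]-2,4,6-trimethoxybenzene-1,3-dicarbaldehyde
Product: 35 5-[(1S)-1-[(1S,4R,4aS,6S,8aR)-4-hydroxy-6-(2-hydroxypropan-2-yl)-4,8a-dimethyldecahydronaphthalen-1-yl]-3-methylbutyl]-2,4,6-trihydroxybenzene-1,3-dicarbaldehyde (CNP0409870.3)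
Conditions: NaSEt (12 equiv), DMF, 120 °C; then 1 M HCl
Reagents that add atoms: none
Why: Nucleophilic (SN2) O-demethylation by thiolate, each methoxy group being activated by an ortho or para formyl group, under basic conditions that spare the tertiary alcohols and the stereocentres.

## Compound list

1 | resorcinol | Oc1cccc(O)c1 | starting material
2 | 1,3-dimethoxybenzene | COc1cccc(OC)c1 | intermediate
3 | 2-(3,5-dimethoxyphenyl)-4,4,5,5-tetramethyl-1,3,2-dioxaborolane | COc1cc(OC)cc(c1)B1OC(C)(C)C(C)(C)O1 | intermediate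
4 | 3,5-dimethoxyphenol | COc1cc(O)cc(OC)c1 | intermediate
5 | 1,3,5-trimethoxybenzene | COc1cc(OC)cc(OC)c1 | intermediate
6 | N,N-dimethyl-1-(2,4,6-trimethoxyphenyl)methaniminium chloride | COc1cc(OC)c(C=[N+](C)C)c(OC)c1.[Cl-] | intermediate
7 | 2,4,6-trimethoxybenzaldehyde | COc1cc(OC)c(C=O)c(OC)c1 | intermediate
8 | 3-methoxy-3-oxopropanoic acid (monomethyl malonate) | COC(=O)CC(O)=O | starting material
9 | 2-(methoxycarbonyl)-3-(2,4,6-trimethoxyphenyl)prop-2-enoic acid | COC(=O)C(=Cc1c(OC)cc(OC)cc1OC)C(O)=O | intermediate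
10 | methyl (E)-3-(2,4,6-trimethoxyphenyl)prop-2-enoate | COC(=O)/C=C/c1c(OC)cc(OC)cc1OC | intermediate
11 | (E)-3-(2,4,6-trimethoxyphenyl)prop-2-en-1-ol | OC/C=C/c1c(OC)cc(OC)cc1OC | intermediate
12 | methyl (E)-3-(2,4,6-trimethoxyphenyl)prop-2-en-1-yl carbonate | COC(=O)OC/C=C/c1c(OC)cc(OC)cc1OC | intermediate
13 | cyclohexane-1,3-dione | O=C1CCCC(=O)C1 | starting material
14 | 3-ethoxycyclohex-2-en-1-one | CCOC1=CC(=O)CCC1 | intermediate
15 | allylmagnesium bromide | C=CC[Mg]Br | starting material
16 | bromomagnesium 1-allyl-3-ethoxycyclohex-2-en-1-olate | CCOC1=CC(CC=C)(O[Mg]Br)CCC1 | intermediate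
17 | 3-allylcyclohex-2-en-1-one | C=CCC1=CC(=O)CCC1 | intermediate
18 | methyl 2-(bromomethyl)prop-2-enoate | C=C(CBr)C(=O)OC | starting material
19 | dimethylaluminium (3S)-3-allyl-3-methylcyclohex-1-en-1-olate | C=CC[C@]1(C)CCCC(O[Al](C)C)=C1 | intermediate
20 | methyl 2-{[(2S)-2-allyl-2-methyl-6-oxocyclohexyl]methyl}prop-2-enoate (C5 epimer mixture) | C=CC[C@]1(C)CCCC(=O)C1CC(=C)C(=O)OC | intermediate
21 | methyl 10α-methyl-4-oxodecal-7-ene-7-carboxylate (C5 epimer mixture) | C1CCC(=O)C2CC(C(=O)OC)=CC[C@]12C | intermediate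
22 | methyl 10α-methyl-4-oxodecalin-7-carboxylate (C5 and C7 epimer mixture) | C1CCC(=O)C2CC(C(=O)OC)CC[C@]12C | intermediate
23 | methyl 10α-methyl-4-oxo-5βH-decalin-7α-carboxylate, i.e. methyl (2S,4aS,8aS)-4a-methyl-8-oxodecahydronaphthalene-2-carboxylate | C1CCC(=O)[C@H]2C[C@@H](C(=O)OC)CC[C@]12C | intermediate
24 | methyl 10α-methyl-4-(trimethylsilyloxy)-5βH-decal-3-ene-7α-carboxylate | C1CC=C(O[Si](C)(C)C)[C@H]2C[C@@H](C(=O)OC)CC[C@]12C | intermediate
25 | methyl 10α-methyl-4-oxo-5βH-decal-2-ene-7α-carboxylate | C1C=CC(=O)[C@H]2C[C@@H](C(=O)OC)CC[C@]12C | intermediate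
26 | methyl 10α-methyl-4-(trimethylsilyloxy)-5βH-decala-1,3-diene-7α-carboxylate | C1=CC=C(O[Si](C)(C)C)[C@H]2C[C@@H](C(=O)OC)CC[C@]12C | intermediate
27 | methyl 1β-[(1S)-1-(2,4,6-trimethoxyphenyl)prop-2-enyl]-10α-methyl-4-oxo-5βH-decal-2-ene-7α-carboxylate | C=C[C@H](c1c(OC)cc(OC)cc1OC)[C@@H]1C=CC(=O)[C@H]2C[C@@H](C(=O)OC)CC[C@]12C | intermediate
28 | 2-methylbut-2-ene | CC=C(C)C | starting material
29 | methyl 1β-[(1S)-3-methyl-1-(2,4,6-trimethoxyphenyl)but-2-enyl]-10α-methyl-4-oxo-5βH-decal-2-ene-7α-carboxylate | CC(C)=C[C@H](c1c(OC)cc(OC)cc1OC)[C@@H]1C=CC(=O)[C@H]2C[C@@H](C(=O)OC)CC[C@]12C | intermediate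
30 | methyl 1β-[(1S)-3-methyl-1-(2,4,6-trimethoxyphenyl)butyl]-10α-methyl-4-oxo-5βH-decalin-7α-carboxylate | CC(C)C[C@H](c1c(OC)cc(OC)cc1OC)[C@@H]1CCC(=O)[C@H]2C[C@@H](C(=O)OC)CC[C@]12C | intermediate
31 | 1β-[(1S)-3-methyl-1-(2,4,6-trimethoxyphenyl)butyl]-7α-(2-hydroxypropan-2-yl)-4β,10α-dimethyl-5βH-decalin-4α-ol | CC(C)C[C@H](c1c(OC)cc(OC)cc1OC)[C@@H]1CC[C@@](C)(O)[C@H]2C[C@@H](C(C)(C)O)CC[C@]12C | intermediate
32 | trilithium salt of 31 carrying one aryl CH(OLi)NMe2 group (monoformyl hemiaminal) | CC(C)C[C@H](c1c(OC)c(C(O[Li])N(C)C)c(OC)cc1OC)[C@@H]1CC[C@@](C)(O[Li])[C@H]2C[C@@H](C(C)(C)O[Li])CC[C@]12C | intermediate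
33 | tetralithium salt carrying two aryl CH(OLi)NMe2 groups (bisformyl hemiaminal) | CC(C)C[C@H](c1c(OC)c(C(O[Li])N(C)C)c(OC)c(C(O[Li])N(C)C)c1OC)[C@@H]1CC[C@@](C)(O[Li])[C@H]2C[C@@H](C(C)(C)O[Li])CC[C@]12C | intermediate
34 | 5-[(1S)-1-(4α-hydroxy-7α-(2-hydroxypropan-2-yl)-4β,10α-dimethyl-5βH-decalin-1β-yl)-3-methylbutyl]-2,4,6-trimethoxybenzene-1,3-dicarbaldehyde | CC(C)C[C@H](c1c(OC)c(C=O)c(OC)c(C=O)c1OC)[C@@H]1CC[C@@](C)(O)[C@H]2C[C@@H](C(C)(C)O)CC[C@]12C | intermediate
35 | 5-[(1S)-1-[(1S,4R,4aS,6S,8aR)-4-hydroxy-6-(2-hydroxypropan-2-yl)-4,8a-dimethyldecahydronaphthalen-1-yl]-3-methylbutyl]-2,4,6-trihydroxybenzene-1,3-dicarbaldehyde | CC(C)C[C@H](c1c(O)c(C=O)c(O)c(C=O)c1O)[C@@H]1CC[C@@](C)(O)[C@H]2C[C@@H](C(C)(C)O)CC[C@]12C | target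

## Step count

Total steps: 20. Longest linear sequence: 13 steps (steps 1–7 or steps 8–14, then steps 15–20), i.e. 13/20 of the total.

## Steps most likely to fail, with fallbacks

**Step 15 (proposed new iridium-catalysed vinylogous allylic alkylation).** It may give attack at C3 instead of C1, or the hindered 2,6-dialkoxy cinnamyl unit may not react. The fallback uses known chemistry and sets out from 26 and aldehyde 7. Isobutylmagnesium bromide is added to 7 (THF, 0 °C) to give racemic 3-methyl-1-(2,4,6-trimethoxyphenyl)butan-1-ol F1. F1 is ionised with BF3·OEt2 (CH2Cl2, −78 °C) in the presence of 26, a vinylogous Mukaiyama-type SN1 alkylation of a silyl dienol ether by a trialkoxybenzyl cation, which gives methyl 1β-[(1S)-3-methyl-1-(2,4,6-trimethoxyphenyl)butyl]-10α-methyl-4-oxo-5βH-decal-2-ene-7α-carboxylate F2. C1 is again set anti to the angular methyl; Ca is under substrate control only, so the benzylic epimer would have to be removed by chromatography. Hydrogenation of F2 under the conditions of step 17 returns to the route at 30.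

**Step 14 (regioselective dienol ether formation).** Soft enolisation may give the cross-conjugated C4=C5 isomer. The fallback sets out from 25. Deconjugative ketalisation (ethylene glycol, p-TsOH, benzene, Dean–Stark) moves the double bond to C1=C2 and gives methyl 4,4-ethylenedioxy-10α-methyl-5βH-decal-1-ene-7α-carboxylate F3. Mild hydrolysis (PPTS, aqueous acetone, 0 °C) gives the β,γ-unsaturated ketone methyl 10α-methyl-4-oxo-5βH-decal-1-ene-7α-carboxylate F4. Kinetic deprotonation of its doubly activated C3–H (LiN(i-Pr)2, THF, −78 °C) with Me3SiCl trapping gives the linear dienol ether regiospecifically and comes back to the route at 26.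

**Step 19 (double ortho-lithiation/formylation).** The second lithiation may stall in the presence of the alkoxides. The fallback sets out from 31. NBS (2.1 equiv, MeCN, 0 °C) brominates both free aryl positions to give 1β-[(1S)-1-(3,5-dibromo-2,4,6-trimethoxyphenyl)-3-methylbutyl]-7α-(2-hydroxypropan-2-yl)-4β,10α-dimethyl-5βH-decalin-4α-ol F5. Bromine–lithium exchange (MeLi to deprotonate the alcohols, then t-BuLi, THF, −78 °C) and quench with DMF, repeated in the same flask for the second bromide, gives the dialdehyde and comes back to the route at 34.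

## Further compounds

F1 | step 15 | 3-methyl-1-(2,4,6-trimethoxyphenyl)butan-1-ol (racemic) | CC(C)CC(O)c1c(OC)cc(OC)cc1OC
F2 | step 15 | methyl 1β-[(1S)-3-methyl-1-(2,4,6-trimethoxyphenyl)butyl]-10α-methyl-4-oxo-5βH-decal-2-ene-7α-carboxylate | CC(C)C[C@H](c1c(OC)cc(OC)cc1OC)[C@@H]1C=CC(=O)[C@H]2C[C@@H](C(=O)OC)CC[C@]12C
F3 | step 14 | methyl 4,4-ethylenedioxy-10α-methyl-5βH-decal-1-ene-7α-carboxylate | C1=CCC3(OCCO3)[C@H]2C[C@@H](C(=O)OC)CC[C@]12C
F4 | step 14 | methyl 10α-methyl-4-oxo-5βH-decal-1-ene-7α-carboxylate | C1=CCC(=O)[C@H]2C[C@@H](C(=O)OC)CC[C@]12C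
F5 | step 19 | 1β-[(1S)-1-(3,5-dibromo-2,4,6-trimethoxyphenyl)-3-methylbutyl]-7α-(2-hydroxypropan-2-yl)-4β,10α-dimethyl-5βH-decalin-4α-ol | CC(C)C[C@H](c1c(OC)c(Br)c(OC)c(Br)c1OC)[C@@H]1CC[C@@](C)(O)[C@H]2C[C@@H](C(C)(C)O)CC[C@]12C
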